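**Retrosynthetic overview**
1. Target ⇐ O-debenzylation and hydride reduction of a 3-acyl group in a trans-2-aryl-2,3-dihydrobenzofuran-3-carbonyl pyrazole.
2. Key disconnection C3–C3a of the dihydrofuran ring (ring B, the only ring made; rings A and C are bought): enantioselective 6π photocyclization and 1,4-hydrogen shift of an achiral, flat β-aryloxy enoyl pyrazole, which sets C2 and C3 together.
3. Enabling feature: the aryl vinyl ether triad C3a=C7a (ring A)–O1–C2=C3, a six-electron array (two π bonds and an oxygen lone pair), with a hydrogen on C3a that can move to C2. The acylpyrazole on C3 is a temporary activating and catalyst-binding group that ends as the CH2OH group.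
4. The enol ether ⇐ oxa-Michael addition of methyl dihydroferulate to an aryl ynoyl pyrazole ⇐ aryl propiolic acid ⇐ 4-(benzyloxy)-3,5-dimethoxybenzaldehyde (Corey–Fuchs reaction, CO2).

Key step: step 5

Assumption: the sense of induction of the chiral-at-metal rhodium catalyst on this new substrate class cannot be assigned with certainty in advance; the two enantiomers are equally accessible, and a first small-scale run shows which is the one leading to the (2S,3S) acylpyrazole.

**Step 1**
Reactants: 1 4-(benzyloxy)-3,5-dimethoxybenzaldehyde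
Product: 2 2-(benzyloxy)-5-(2,2-dibromoethenyl)-1,3-dimethoxybenzene
Conditions: CBr4, PPh3, Zn dust, CH2Cl2, rt (ylide pre-formed); then 1, 0 °C to rt
Reagents that add atoms: carbon tetrabromide, BrC(Br)(Br)Br
Why: Corey–Fuchs dibromo-olefination, a Wittig reaction of the ylide Ph3P=CBr2 made in the flask, is dependable for electron-rich aryl aldehydes and creates no stereocentre.

**Step 2**
Reactants: 2 2-(benzyloxy)-5-(2,2-dibromoethenyl)-1,3-dimethoxybenzene
Product: 4 3-[4-(benzyloxy)-3,5-dimethoxyphenyl]prop-2-ynoic acid, via lithium acetylide 3 (not isolated)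
Conditions: n-BuLi (2.2 equiv), THF, −78 to 0 °C; then CO2 (gas), −78 °C to rt; aq. HCl work-up
Reagents that add atoms: carbon dioxide, O=C=O
Why: In the second stage of the Corey–Fuchs reaction, bromine–lithium exchange, Fritsch–Buttenberg–Wiechell rearrangement and deprotonation give the lithium acetylide, whose carboxylation with CO2 is a standard route to aryl propiolic acids and leaves the benzyl and methyl ethers untouched at −78 °C.

**Step 3**
Reactants: 4 3-[4-(benzyloxy)-3,5-dimethoxyphenyl]prop-2-ynoic acid
Product: 5 3-[4-(benzyloxy)-3,5-dimethoxyphenyl]-1-(3,5-dimethyl-1H-pyrazol-1-yl)prop-2-yn-1-one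
Conditions: 3,5-dimethylpyrazole (1.2 equiv), EDC·HCl (1.3 equiv), DMAP (10 mol%), CH2Cl2, 0 °C to rt
Reagents that add atoms: 3,5-dimethyl-1H-pyrazole, Cc1cc(C)[nH]n1
Why: Carbodiimide-mediated N-acylation of the pyrazole N–H gives the N-acylpyrazole, which serves as an activated Michael acceptor for step 4, as a two-point (N,O) binding site for the Lewis acid in step 5 and as an activated amide for the reduction in step 6.

**Step 4**
Reactants: 5 3-[4-(benzyloxy)-3,5-dimethoxyphenyl]-1-(3,5-dimethyl-1H-pyrazol-1-yl)prop-2-yn-1-one; 6 methyl 3-(4-hydroxy-3-methoxyphenyl)propanoate (methyl dihydroferulate)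
Product: 7 methyl 3-[4-({(1Z)-1-[4-(benzyloxy)-3,5-dimethoxyphenyl]-3-(3,5-dimethyl-1H-pyrazol-1-yl)-3-oxoprop-1-en-1-yl}oxy)-3-methoxyphenyl]propanoate (Z isomer drawn; an E/Z mixture is acceptable)
Conditions: Cs2CO3 (20 mol%), dry MeCN, rt to 40 °C
Reagents that add atoms: none
Why: Base-catalysed oxa-Michael addition of the phenoxide of 6 to the β-carbon of the ynoyl pyrazole forms the O1–C2 bond with full atom economy, acyl transfer to the phenoxide being disfavoured because pyrazolide is the poorer leaving group, and the double-bond geometry that results is of no consequence for step 5.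

**Step 5**
Reactants: 7 methyl 3-[4-({(1Z)-1-[4-(benzyloxy)-3,5-dimethoxyphenyl]-3-(3,5-dimethyl-1H-pyrazol-1-yl)-3-oxoprop-1-en-1-yl}oxy)-3-methoxyphenyl]propanoate
Product: 9 methyl 3-[(2S,3S)-2-[4-(benzyloxy)-3,5-dimethoxyphenyl]-3-(3,5-dimethyl-1H-pyrazole-1-carbonyl)-7-methoxy-2,3-dihydro-1-benzofuran-5-yl]propanoate (2,3-trans), via carbonyl ylide 8 (not isolated)
Conditions: chiral [Rh(pbt)2(MeCN)2]PF6 (4 mol%, the enantiomer that gives 9; pbt = C,N-cyclometalated 5-tert-butyl-2-phenylbenzothiazole), degassed acetone (0.02 M), blue LEDs (450 nm), rt; then Et3N (0.2 equiv), rt, 1 h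
Reagents that add atoms: none
Why: Proposed new method: two-point N,O binding of the acylpyrazole of 7 to the chiral trivalent rhodium Lewis acid should give the only species that absorbs blue light, and its triplet state, a twisted 1,2-diradical with spin on C3 (α to the acyl group, electrophilic) and on C2 (benzylic and oxygen-bearing), should add through C3 to the electron-rich ortho C–H carbon of ring A and, after intersystem crossing, give carbonyl ylide 8, which rearomatizes ring A by a suprafacial 1,4-hydrogen shift from C3a to C2. The closest known reaction types are the heteroatom-directed photoarylation (6π photocyclization and 1,4-hydrogen shift of 2-aryloxyenones to dihydrobenzofurans and of N-aryl enaminones to 3-acylindolines, in the latter with bond formation α to the carbonyl group as here) and the visible-light [2+2] photocycloaddition of α,β-unsaturated N-acylpyrazoles bound to the same family of chiral-at-metal rhodium catalysts; their combination on a 3-aryloxy enoyl substrate is new. Ring B closes in the conrotatory 6π mode of the O-bridged triene C3a=C7a–O1–C2=C3, which on the triplet surface amounts to a five-membered radical closure onto the arene. C3 is set by the catalyst, whose ligand sphere shields one face of the bound enoyl unit, and C2 is set by the substrate in relay: C3a–H should form syn to the acyl group for steric reasons and is then delivered to the same face of C2, which places the aryl and acyl groups trans, and the brief amine treatment equilibrates any cis isomer at the acidic C3 without touching C2. The step needs regioselectivity between the two ortho carbons of ring A, secured because the other one carries the methoxy group (hindered, and without a hydrogen to shift), and it needs no defined alkene geometry because the triplet state interconverts the E and Z isomers of 7.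

**Step 6**
Reactants: 9 methyl 3-[(2S,3S)-2-[4-(benzyloxy)-3,5-dimethoxyphenyl]-3-(3,5-dimethyl-1H-pyrazole-1-carbonyl)-7-methoxy-2,3-dihydro-1-benzofuran-5-yl]propanoate
Product: 11 methyl 3-[(2S,3R)-2-[4-(benzyloxy)-3,5-dimethoxyphenyl]-3-(hydroxymethyl)-7-methoxy-2,3-dihydro-1-benzofuran-5-yl]propanoate, via aldehyde 10 (not isolated)
Conditions: NaBH4 (3 equiv), THF/H2O 4:1, 0 °C, 30 min; aqueous work-up
Reagents that add atoms: none
Why: N-Acylpyrazoles are activated amides that NaBH4 reduces through the aldehyde to the primary alcohol at 0 °C while a methyl ester is left intact (chemoselective hydride reduction), and neither C2 nor the thermodynamically preferred trans C3 centre is expected to change.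

**Step 7**
Reactants: 11 methyl 3-[(2S,3R)-2-[4-(benzyloxy)-3,5-dimethoxyphenyl]-3-(hydroxymethyl)-7-methoxy-2,3-dihydro-1-benzofuran-5-yl]propanoate
Product: 12 methyl 3-[(2S,3R)-2-(4-hydroxy-3,5-dimethoxyphenyl)-3-(hydroxymethyl)-7-methoxy-2,3-dihydro-1-benzofuran-5-yl]propanoate
Conditions: H2 (1 atm), 10% Pd/C, EtOAc, rt, stopped at full conversion
Reagents that add atoms: none
Why: Catalytic hydrogenolysis of the benzyl aryl ether is expected to be faster than cleavage of the cyclic benzylic C2–O1 bond, so that stopping the reaction at full conversion should give the target with both stereocentres unchanged.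

**Compound list**
1 | 4-(benzyloxy)-3,5-dimethoxybenzaldehyde | COc1cc(C=O)cc(OC)c1OCc1ccccc1 | starting material
2 | 2-(benzyloxy)-5-(2,2-dibromoethenyl)-1,3-dimethoxybenzene | COc1cc(C=C(Br)Br)cc(OC)c1OCc1ccccc1 | intermediate
3 | lithium [4-(benzyloxy)-3,5-dimethoxyphenyl]acetylide (not isolated) | [Li]C#Cc1cc(OC)c(OCc2ccccc2)c(OC)c1 | intermediate
4 | 3-[4-(benzyloxy)-3,5-dimethoxyphenyl]prop-2-ynoic acid | OC(=O)C#Cc1cc(OC)c(OCc2ccccc2)c(OC)c1 | intermediate
5 | 3-[4-(benzyloxy)-3,5-dimethoxyphenyl]-1-(3,5-dimethyl-1H-pyrazol-1-yl)prop-2-yn-1-one | Cc1cc(C)n(n1)C(=O)C#Cc1cc(OC)c(OCc2ccccc2)c(OC)c1 | intermediate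
6 | methyl 3-(4-hydroxy-3-methoxyphenyl)propanoate (methyl dihydroferulate) | COC(=O)CCc1ccc(O)c(OC)c1 | starting material
7 | methyl 3-[4-({(1Z)-1-[4-(benzyloxy)-3,5-dimethoxyphenyl]-3-(3,5-dimethyl-1H-pyrazol-1-yl)-3-oxoprop-1-en-1-yl}oxy)-3-methoxyphenyl]propanoate | Cc1cc(C)n(n1)C(=O)/C=C(\Oc1ccc(CCC(=O)OC)cc1OC)c1cc(OC)c(OCc2ccccc2)c(OC)c1 | intermediate
8 | carbonyl ylide formed from 7 (oxonium O1=C2, carbanion at C7a, ring A dearomatized at C3a, C3a–H syn to the C3 acyl group; not isolated) | COC(=O)CCC1=C[C@H]2[C@H](C(=O)n3nc(C)cc3C)C(c3cc(OC)c(OCc4ccccc4)c(OC)c3)=[O+][C-]2C(OC)=C1 | intermediate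
9 | methyl 3-[(2S,3S)-2-[4-(benzyloxy)-3,5-dimethoxyphenyl]-3-(3,5-dimethyl-1H-pyrazole-1-carbonyl)-7-methoxy-2,3-dihydro-1-benzofuran-5-yl]propanoate | COC(=O)CCc1cc(OC)c2c(c1)[C@H](C(=O)n1nc(C)cc1C)[C@@H](c1cc(OC)c(OCc3ccccc3)c(OC)c1)O2 | intermediate
10 | methyl 3-[(2S,3S)-2-[4-(benzyloxy)-3,5-dimethoxyphenyl]-3-formyl-7-methoxy-2,3-dihydro-1-benzofuran-5-yl]propanoate (not isolated) | COC(=O)CCc1cc(OC)c2c(c1)[C@H](C=O)[C@@H](c1cc(OC)c(OCc3ccccc3)c(OC)c1)O2 | intermediate
11 | methyl 3-[(2S,3R)-2-[4-(benzyloxy)-3,5-dimethoxyphenyl]-3-(hydroxymethyl)-7-methoxy-2,3-dihydro-1-benzofuran-5-yl]propanoate | COC(=O)CCc1cc(OC)c2c(c1)[C@H](CO)[C@@H](c1cc(OC)c(OCc3ccccc3)c(OC)c1)O2 | intermediate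
12 | methyl 3-[(2S,3R)-2-(4-hydroxy-3,5-dimethoxyphenyl)-3-(hydroxymethyl)-7-methoxy-2,3-dihydro-1-benzofuran-5-yl]propanoate | COC(=O)CCc1cc(OC)c2c(c1)[C@H](CO)[C@@H](c1cc(OC)c(O)c(OC)c1)O2 | target

**Step count**
Total: 7 steps. Longest linear sequence: 7 steps (1 to 12); 6 enters at step 4.

**Steps most likely to fail**

Step 5 (Proposed new method). The excited complex may only relax by E/Z isomerization without forming the C3–C3a bond. Closure may also occur at the methoxy-bearing ortho carbon, followed by loss of methanol. Facial discrimination by the catalyst may be poor, and the ring may open by β-elimination during the amine equilibration. The fallback uses known chemistry, sets out from 6 and 1 and comes back to the route at 11. Phenol 6 is iodinated ortho to the hydroxyl group (iodine, NaHCO3, aqueous THF) to methyl 3-(4-hydroxy-3-iodo-5-methoxyphenyl)propanoate F1. Aldehyde 1 is homologated by a Horner–Wadsworth–Emmons reaction (triethyl phosphonoacetate, NaH, THF) to ethyl (2E)-3-[4-(benzyloxy)-3,5-dimethoxyphenyl]prop-2-enoate F2. This is reduced (i-Bu2AlH, CH2Cl2, −78 °C) to (2E)-3-[4-(benzyloxy)-3,5-dimethoxyphenyl]prop-2-en-1-ol F3 and acylated (methyl chloroformate, pyridine) to (2E)-3-[4-(benzyloxy)-3,5-dimethoxyphenyl]prop-2-en-1-yl methyl carbonate F4. Iridium-catalysed branch-selective enantioselective allylic etherification of F4 with the sodium salt of F1 ([Ir(cod)Cl]2, (Sa,S,S)-binaphthol-derived bis(1-phenylethyl)phosphoramidite or its antipode, THF, 50 °C) should give methyl 3-[4-({(1S)-1-[4-(benzyloxy)-3,5-dimethoxyphenyl]prop-2-en-1-yl}oxy)-3-iodo-5-methoxyphenyl]propanoate F5, in which C2 is set by the catalyst. An oxygenative 5-exo-trig aryl radical cyclization (Bu3SnH added slowly, dry air, toluene, 60 °C, then PPh3) then closes the same C3–C3a bond. C3 is expected trans to the C2 aryl group from the chair-like transition state, and the primary radical is trapped by oxygen and reduced to the alcohol, which is 11.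

Step 4. Conjugate addition to the electron-rich aryl alkyne may be sluggish, and acyl transfer to the phenoxide or hydrolysis of the acylpyrazole may compete. The fallback sets out from 2 (with 6) and comes back at 7. Dibromoalkene 2 is converted as in step 2 into lithium acetylide 3, which is quenched with allyl chloroformate to give prop-2-en-1-yl 3-[4-(benzyloxy)-3,5-dimethoxyphenyl]prop-2-ynoate F6. Conjugate addition of 6 to this ester (K2CO3, DMF, 80 °C), which cannot suffer acyl transfer, should give prop-2-en-1-yl (2Z)-3-[4-(benzyloxy)-3,5-dimethoxyphenyl]-3-[2-methoxy-4-(3-methoxy-3-oxopropyl)phenoxy]prop-2-enoate F7. Deallylation (Pd(PPh3)4, morpholine, THF, rt) gives (2Z)-3-[4-(benzyloxy)-3,5-dimethoxyphenyl]-3-[2-methoxy-4-(3-methoxy-3-oxopropyl)phenoxy]prop-2-enoic acid F8, which is coupled with 3,5-dimethylpyrazole (EDC·HCl, DMAP, CH2Cl2) to 7.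

Step 7. Over-reduction by hydrogenolytic cleavage of the cyclic benzylic C2–O1 bond may compete with O-debenzylation. The fallback sets out from 11 and comes back at 12. It replaces the reductive cleavage by a heterolytic benzyl transfer: BCl3 with pentamethylbenzene as cation scavenger, CH2Cl2, −78 °C, then methanol quench. Chelation of boron between the benzyloxy and ortho-methoxy oxygens should make this ether the fastest to cleave, and no hydrogen is present to open ring B. This fallback makes no further compound (entry F0).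

**Further compounds**
F1 | step 5 | methyl 3-(4-hydroxy-3-iodo-5-methoxyphenyl)propanoate | COC(=O)CCc1cc(I)c(O)c(OC)c1
F2 | step 5 | ethyl (2E)-3-[4-(benzyloxy)-3,5-dimethoxyphenyl]prop-2-enoate | CCOC(=O)/C=C/c1cc(OC)c(OCc2ccccc2)c(OC)c1
F3 | step 5 | (2E)-3-[4-(benzyloxy)-3,5-dimethoxyphenyl]prop-2-en-1-ol | OC/C=C/c1cc(OC)c(OCc2ccccc2)c(OC)c1
F4 | step 5 | (2E)-3-[4-(benzyloxy)-3,5-dimethoxyphenyl]prop-2-en-1-yl methyl carbonate | COC(=O)OC/C=C/c1cc(OC)c(OCc2ccccc2)c(OC)c1
F5 | step 5 | methyl 3-[4-({(1S)-1-[4-(benzyloxy)-3,5-dimethoxyphenyl]prop-2-en-1-yl}oxy)-3-iodo-5-methoxyphenyl]propanoate | C=C[C@@H](c1cc(OC)c(OCc2ccccc2)c(OC)c1)Oc1c(I)cc(CCC(=O)OC)cc1OC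
F6 | step 4 | prop-2-en-1-yl 3-[4-(benzyloxy)-3,5-dimethoxyphenyl]prop-2-ynoate | C=CCOC(=O)C#Cc1cc(OC)c(OCc2ccccc2)c(OC)c1
F7 | step 4 | prop-2-en-1-yl (2Z)-3-[4-(benzyloxy)-3,5-dimethoxyphenyl]-3-[2-methoxy-4-(3-methoxy-3-oxopropyl)phenoxy]prop-2-enoate | C=CCOC(=O)/C=C(\Oc1ccc(CCC(=O)OC)cc1OC)c1cc(OC)c(OCc2ccccc2)c(OC)c1
F8 | step 4 | (2Z)-3-[4-(benzyloxy)-3,5-dimethoxyphenyl]-3-[2-methoxy-4-(3-methoxy-3-oxopropyl)phenoxy]prop-2-enoic acid | OC(=O)/C=C(\Oc1ccc(CCC(=O)OC)cc1OC)c1cc(OC)c(OCc2ccccc2)c(OC)c1
F0 | step 7 | none | none
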